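| flask | starting material | partner | temperature | remark | time |
|---|---|---|---|---|---|
| alder | 0.050 M | 2.5 equiv | 0 °C | run made earlier |  |
| ash | 0.075 M | 2.5 equiv | 30 °C | run made earlier |  |
| violet | 0.10 M | 2.50 equiv | 30 °C |  | 20 h |
| ochre | 0.10 M | 2.50 equiv |  | at 5 °C until 15 h, from then on at 55 °C | 20 h |
| red | 0.10 M | 2.50 equiv | 5 °C |  | 20 h |
| grey | 0.10 M | 2.50 equiv | 55 °C |  | 20 h |

| run | time / h | target / % |
|---|---|---|
| alder | 12.0 | 10.7 |
| alder | 20.0 | 18.6 |
| alder | 40.0 | 29.7 |
| alder | 48.0 | 30.8 |
| ash | 2.50 | 1.1 |
| ash | 5.00 | 0.5 |
| ash | 8.00 | 0.4 |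
| ash | 10.0 | 0.6 |
| ash | 12.0 | 0.3 |

(readings scatter by 0.5 percentage points)

- the numbers in the tables scatter by 0.5 percentage points (one standard deviation)

* the flask that comes out highest in amount of target, in percent of the starting material charged, or "all alike" when all lie within 1.5 percentage points (violet / ochre / red / grey / all alike)
* target at the end, in percent of the starting material charged, violet
* target at the end, in percent of the starting material charged, ochre
* target at the end, in percent of the starting material charged, red
* target at the end, in percent of the starting material charged, grey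

- Closed at constant volume, each flask keeps its charge, so a reading in percent of starting material is a share of a fixed sum, and I can set flasks of different strength side by side.
- The alder run levels off at 30.8%, which I take as the plateau; at 20.0 h it reads 18.6%.
- I treat the climb as pseudo-first-order with partner in excess, so the share of the plateau still missing falls as e^−N, and the alder reading gives N = 0.926.
- The clock number N, scaled from that alder value by partner molarity times hours, counts how many e-fold closings of the gap a flask gets: for red, 1.85, twice the alder value.
- The readings give no figure for the warming from 0 °C to 5 °C, so I leave it out, and red then comes to 26.0%.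
- One number is not enough: the ash run has N = 0.833 at 12.0 h, which calls for 17.4%, yet it reads 0.3%.
- So warmth acts on target in a way N does not count, and from these readings I cannot tell by which route.
- Ash reads 0.5% at 5.00 h and 30 °C, and ochre spends 5.00 h at the warmer 55 °C, so I expect ochre, violet and grey near or under the late ash readings, and red highest.
- The forecast names red, with violet 0.7%, ochre 0.1%, red 28% and grey 0.1%, since “warmth kills it”.
- The flasks give red as highest, with violet 0.00718%, ochre 0%, red 27.9% and grey 0%.

    starting material + partner → intermediate + by-product (k = 1.90 × 10⁻⁴ M⁻¹ s⁻¹, Ea = 65.0 kJ mol⁻¹)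
    intermediate ⇌ target (K = 1.10, k = 3.90 × 10⁻⁵ s⁻¹, Ea = 98.0 kJ mol⁻¹, ΔH = −59.0 kJ mol⁻¹)
    intermediate ⇌ isomer of the product (K = 2.10, k = 6.40 × 10⁻⁷ s⁻¹, Ea = 96.0 kJ mol⁻¹, ΔH = −34.0 kJ mol⁻¹)
    2 partner → self-condensation product (k = 1.60 × 10⁻⁵ M⁻¹ s⁻¹, Ea = 68.0 kJ mol⁻¹)
    intermediate → decomposed reagent (k = 1.70 × 10⁻⁵ s⁻¹, Ea = 90.0 kJ mol⁻¹)
    (constants at 5 °C)

Red, at N = 1.85, was reckoned at 26.0% and reads 27.9%. The same flask as red with 1.00 equiv of partner has N = 0.741, which gives 16.1%, and it reads 17.6%. The main reason for the warm collapse is the backward run from target to intermediate: grey ends at 0%, and without that step it ends at 79.5%.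

The data are simulated on assumed constants, and the scatter is random.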